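## Retrosynthetic overview

- Last step: one hydrogenation removes both O-benzyl groups and saturates the chain alkene, so the two acetates never meet base or Lewis acid.
- CO2H comes from an aryl C–H (Vilsmeier–Haack formylation, then Pinnick oxidation), installed only after both carbinols are acetylated so that no dihydroisocoumarin lactone can form.
- The chain is joined by cross-metathesis of an aryl decenol with (R)-pent-4-en-2-ol, which brings the methyl carbinol centre from the chiral pool.
- The ArCH2–CH(OH) bond comes from an aryl Grignard reagent opening (S)-1,2-epoxy-9-decene (from hydrolytic kinetic resolution), which fixes the homobenzylic centre.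
- No ring is built; the benzene ring is bought as 1,3-bis(benzyloxy)-5-bromobenzene.

Assumption: racemic 1,2-epoxy-9-decene, 1,3-bis(benzyloxy)-5-bromobenzene and (R)-pent-4-en-2-ol are bought, and the metathesis alkene is carried as an E/Z mixture (E major, E drawn) because its geometry is erased in the last step.

## Route

Step 1
Reactants: 1 rac-2-(oct-7-en-1-yl)oxirane (1,2-epoxy-9-decene)
Product: 2 (2S)-2-(oct-7-en-1-yl)oxirane
Conditions: (S,S)-(salen)Co(OAc) (0.5 mol%; trivalent cobalt, made from (S,S)-(salen)Co with AcOH in air; salen = N,N'-bis(3,5-di-tert-butylsalicylidene)cyclohexane-1,2-diamine dianion), H2O (0.55 equiv), neat, 0 °C → rt, 16 h; vacuum distillation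
Reagents that add atoms: none
Why: Jacobsen hydrolytic kinetic resolution, in which the (S,S)-catalyst hydrolyses the (R)-epoxide much faster, so the unreacted (S)-epoxide (the future homobenzylic carbinol carbon) is distilled off in high ee.

Step 2
Reactants: 3 1,3-bis(benzyloxy)-5-bromobenzene; 2 (2S)-2-(oct-7-en-1-yl)oxirane
Product: 5 (2S)-1-[3,5-bis(benzyloxy)phenyl]dec-9-en-2-ol, via aryl Grignard reagent 4 (not isolated)
Conditions: Mg, THF, 50 °C (3 → 4, 1.3 equiv); CuI (10 mol%), then 2, −30 → 0 °C; sat. aq NH4Cl
Reagents that add atoms: none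
Why: Copper-catalysed Grignard opening of a terminal epoxide (SN2 at the unsubstituted CH2), so the C–O bond at the stereocentre is never broken and the (S) configuration of 2 becomes the (2S)-carbinol.

Step 3
Reactants: 5 (2S)-1-[3,5-bis(benzyloxy)phenyl]dec-9-en-2-ol; 6 (2R)-pent-4-en-2-ol
Product: 7 (2R,4E,12S)-13-[3,5-bis(benzyloxy)phenyl]tridec-4-ene-2,12-diol
Conditions: second-generation Grubbs catalyst (5 mol%), 1,4-benzoquinone (10 mol%), 6 (4 equiv), CH2Cl2, 40 °C, argon sparge
Reagents that add atoms: none
Why: Olefin cross-metathesis of two unhindered terminal alkenes, driven by loss of ethene and the excess of cheap 6, which supplies the (R) methyl carbinol centre ready-made while neither carbinol is touched.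

Step 4
Reactants: 7 (2R,4E,12S)-13-[3,5-bis(benzyloxy)phenyl]tridec-4-ene-2,12-diol
Product: 8 (2R,4E,12S)-13-[3,5-bis(benzyloxy)phenyl]tridec-4-ene-2,12-diyl diacetate
Conditions: Ac2O (4 equiv), pyridine, DMAP (5 mol%), CH2Cl2, 0 °C → rt
Reagents that add atoms: acetic anhydride, CC(=O)OC(C)=O
Why: DMAP-catalysed O-acylation of both secondary alcohols with retention (only O–H bonds react), and capping the homobenzylic oxygen now is what prevents lactonisation onto the carboxyl group introduced next.

Step 5
Reactants: 8 (2R,4E,12S)-13-[3,5-bis(benzyloxy)phenyl]tridec-4-ene-2,12-diyl diacetate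
Product: 10 (2R,4E,12S)-13-[3,5-bis(benzyloxy)-2-formylphenyl]tridec-4-ene-2,12-diyl diacetate, via aryl iminium salt 9 (not isolated)
Conditions: POCl3 (1.5 equiv), DMF, 0 → 50 °C, 3 h; then aq NaOAc, rt
Reagents that add atoms: N,N-dimethylformamide, CN(C)C=O; water, O
Why: Vilsmeier–Haack formylation, in which the chloroiminium ion attacks the ring carbon next to the side chain (para to one benzyloxy group and ortho to the other, less hindered than the carbon between the two ethers) and the iminium salt is hydrolysed to the aldehyde on work-up, while esters and the isolated alkene are inert.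

Step 6
Reactants: 10 (2R,4E,12S)-13-[3,5-bis(benzyloxy)-2-formylphenyl]tridec-4-ene-2,12-diyl diacetate
Product: 11 2-[(2S,9E,12R)-2,12-bis(acetyloxy)tridec-9-en-1-yl]-4,6-bis(benzyloxy)benzoic acid
Conditions: NaClO2 (3 equiv), NaH2PO4 (3 equiv), 2-methyl-2-butene (20 equiv), tBuOH/THF/H2O, 0 °C → rt
Reagents that add atoms: sodium chlorite, [Na+].[O-]Cl=O
Why: Pinnick oxidation, in which buffered chlorous acid converts the aldehyde to the acid without touching acetates, benzyl ethers or stereocentres, while 2-methyl-2-butene traps HOCl before it can chlorinate the electron-rich ring or the chain alkene.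

Step 7
Reactants: 11 2-[(2S,9E,12R)-2,12-bis(acetyloxy)tridec-9-en-1-yl]-4,6-bis(benzyloxy)benzoic acid
Product: 12 2-[(2S,12R)-2,12-bis(acetyloxy)tridecyl]-4,6-dihydroxybenzoic acid
Conditions: H2 (1 atm), 10% Pd/C, EtOAc, rt
Reagents that add atoms: none
Why: Heterogeneous catalytic hydrogenation and hydrogenolysis, which cleaves both aryl benzyl ethers and saturates the chain alkene under neutral conditions, so the two non-benzylic secondary acetates, the free acid and both stereocentres survive.

## Compound list

1 | rac-2-(oct-7-en-1-yl)oxirane (1,2-epoxy-9-decene) | C=CCCCCCCC1CO1 | starting material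
2 | (2S)-2-(oct-7-en-1-yl)oxirane | C=CCCCCCC[C@H]1CO1 | intermediate
3 | 1,3-bis(benzyloxy)-5-bromobenzene | Brc1cc(OCc2ccccc2)cc(OCc2ccccc2)c1 | starting material
4 | [3,5-bis(benzyloxy)phenyl]magnesium bromide | Br[Mg]c1cc(OCc2ccccc2)cc(OCc2ccccc2)c1 | intermediate (not isolated)
5 | (2S)-1-[3,5-bis(benzyloxy)phenyl]dec-9-en-2-ol | C=CCCCCCC[C@H](O)Cc1cc(OCc2ccccc2)cc(OCc2ccccc2)c1 | intermediate
6 | (2R)-pent-4-en-2-ol | C=CC[C@@H](C)O | starting material
7 | (2R,4E,12S)-13-[3,5-bis(benzyloxy)phenyl]tridec-4-ene-2,12-diol (aryl-end carbinol S, methyl-end carbinol R; E major) | C[C@@H](O)C/C=C/CCCCCC[C@H](O)Cc1cc(OCc2ccccc2)cc(OCc2ccccc2)c1 | intermediate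
8 | (2R,4E,12S)-13-[3,5-bis(benzyloxy)phenyl]tridec-4-ene-2,12-diyl diacetate | C[C@@H](OC(C)=O)C/C=C/CCCCCC[C@H](OC(C)=O)Cc1cc(OCc2ccccc2)cc(OCc2ccccc2)c1 | intermediate
9 | {2,4-bis(benzyloxy)-6-[(2S,9E,12R)-2,12-bis(acetyloxy)tridec-9-en-1-yl]benzylidene}dimethylammonium dichlorophosphate | C[C@@H](OC(C)=O)C/C=C/CCCCCC[C@H](OC(C)=O)Cc1cc(OCc2ccccc2)cc(OCc2ccccc2)c1C=[N+](C)C.[O-]P(=O)(Cl)Cl | intermediate (not isolated)
10 | (2R,4E,12S)-13-[3,5-bis(benzyloxy)-2-formylphenyl]tridec-4-ene-2,12-diyl diacetate | C[C@@H](OC(C)=O)C/C=C/CCCCCC[C@H](OC(C)=O)Cc1cc(OCc2ccccc2)cc(OCc2ccccc2)c1C=O | intermediate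
11 | 2-[(2S,9E,12R)-2,12-bis(acetyloxy)tridec-9-en-1-yl]-4,6-bis(benzyloxy)benzoic acid | C[C@@H](OC(C)=O)C/C=C/CCCCCC[C@H](OC(C)=O)Cc1cc(OCc2ccccc2)cc(OCc2ccccc2)c1C(=O)O | intermediate
12 | 2-[(2S,12R)-2,12-bis(acetyloxy)tridecyl]-4,6-dihydroxybenzoic acid | CC(=O)O[C@@H](CCCCCCCCC[C@@H](C)OC(C)=O)Cc1cc(O)cc(O)c1C(=O)O | target

## Step count, longest linear sequence, risks and fallbacks

Total step count: 7. Longest linear sequence: 7 steps (1 → 2 → 5 → 7 → 8 → 10 → 11 → 12); compounds 3 and 6 enter as bought materials.

Step 2 is at risk because the Grignard reagent may form sluggishly and magnesium bromide can open the epoxide to a bromohydrin. The fallback sets out from 3, used directly as the aryl bromide together with epoxide 2, and comes back at 5. It is a nickel-catalysed reductive cross-electrophile coupling with no organomagnesium reagent: NiCl2(dme) (10 mol%), 2,2'-bipyridine (10 mol%), NaI (25 mol%), Et3N·HCl (1 equiv), Mn powder (2 equiv), DMPU, rt. Iodide opens 2 at the unsubstituted carbon to give (2S)-1-iododec-9-en-2-ol F1 in the flask, and the nickel catalyst joins its CH2–I carbon to the aryl group of 3. The carbinol centre is not touched, so 5 is formed with the same (S) configuration.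

Step 3 is at risk because metathesis of two terminal alkenes gives statistical homodimers, and ruthenium hydrides formed in the presence of free carbinols can move the double bond and shorten the chain. The fallback sets out from 5 and comes back at 8, reversing the order of acylation and C–C coupling so that no free alcohol meets the catalyst. Acetylation of 5 (Ac2O, pyridine, DMAP) gives (2S)-1-[3,5-bis(benzyloxy)phenyl]dec-9-en-2-yl acetate F2. Acetylation of 6 in the same way gives (2R)-pent-4-en-2-yl acetate F3, which is distilled. The two esters are then coupled (F3 in threefold excess, second-generation Hoveyda–Grubbs catalyst, toluene, 60 °C, argon sparge) to give 8 itself, so 7 is bypassed and the route continues with step 5.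

Step 5 is at risk because some formylation may occur between the two benzyloxy groups, and the acidic medium may remove some benzyl groups. The fallback sets out from 8 and comes back at 12, replacing formylation and oxidation by halogenation and carbonylation. NBS in MeCN at 0 °C brominates the ring carbon next to the side chain to give (2R,4E,12S)-13-[3,5-bis(benzyloxy)-2-bromophenyl]tridec-4-ene-2,12-diyl diacetate F4. Palladium-catalysed alkoxycarbonylation (Pd(OAc)2 5 mol%, Xantphos 10 mol%, CO 1 atm, BnOH 3 equiv, Et3N, toluene, 90 °C) converts it into benzyl 2-[(2S,9E,12R)-2,12-bis(acetyloxy)tridec-9-en-1-yl]-4,6-bis(benzyloxy)benzoate F5. Hydrogenation under the conditions of step 7 then removes all three benzyl groups and saturates the alkene to give 12 directly, bypassing 10 and 11.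

## Further compounds

F1 | step 2 | (2S)-1-iododec-9-en-2-ol | C=CCCCCCC[C@H](O)CI
F2 | step 3 | (2S)-1-[3,5-bis(benzyloxy)phenyl]dec-9-en-2-yl acetate | C=CCCCCCC[C@H](OC(C)=O)Cc1cc(OCc2ccccc2)cc(OCc2ccccc2)c1
F3 | step 3 | (2R)-pent-4-en-2-yl acetate | C=CC[C@@H](C)OC(C)=O
F4 | step 5 | (2R,4E,12S)-13-[3,5-bis(benzyloxy)-2-bromophenyl]tridec-4-ene-2,12-diyl diacetate | C[C@@H](OC(C)=O)C/C=C/CCCCCC[C@H](OC(C)=O)Cc1cc(OCc2ccccc2)cc(OCc2ccccc2)c1Br
F5 | step 5 | benzyl 2-[(2S,9E,12R)-2,12-bis(acetyloxy)tridec-9-en-1-yl]-4,6-bis(benzyloxy)benzoate | C[C@@H](OC(C)=O)C/C=C/CCCCCC[C@H](OC(C)=O)Cc1cc(OCc2ccccc2)cc(OCc2ccccc2)c1C(=O)OCc1ccccc1
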